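The numbers belong to no real substance; no experiment stands behind them.

The slowness of this ring can be counted in powers of ten.

    starting material ⇌ target (K1 = 7.42, k1 = 1.59 × 10⁻⁴ s⁻¹)
    target ⇌ isomer of the product (K2 = 0.23, k2 = 1.13 × 10⁻⁴ s⁻¹)
    isomer of the product ⇌ starting material (k3 = 6.17 × 10⁻⁴ s⁻¹)

| flask | starting material | time | remark |
|---|---|---|---|
| winter | 1.5 M | 80 min | a closed flask charged with all of it at once and left for 80 min |
| summer | 1.5 M |  | a single well-mixed tank run continuously and read at steady state, 80 min in it on average |

- the set-up with the highest share of target in all that became target or isomer of the product, at the outlet or at the end ("none" if the first two lie within 2 percentage points) (winter / summer / none)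
- share of target in all that became target or isomer of the product, at the outlet or at the end, winter
- share of target in all that became target or isomer of the product, at the outlet or at the end, summer

- the stated concentrations are those of everything mixed, before any reaction; amounts are the same in each set-up
- run time (winter): 80 min

Which numbers must we know well? The charge does not count: every step is first order, so 1.5 M cancels from the share [target]/([target] + [isomer of the product]). At equilibrium that share is 1/(1 + second equilibrium constant), or 81.3%, and twice that constant gives 68.5%, so it matters.

We follow the rates through the slow relaxation rate, the smaller root of the ring's quadratic, whose six constants sum to 0.147 min⁻¹. Twice the second rate constant gives 0.0461 min⁻¹, and twice the third gives 0.0295 min⁻¹. The second must be known better than the third. The rate itself is 0.0287 min⁻¹.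

In the winter flask that makes 1.00: the decade count, the powers of ten lost by target's distance from equilibrium during the run. By this count the distance left in the winter flask is 10.0%; for the summer tank we take 1/(1 + rate × mean stay), or 30.3%. We give isomer 63.1% of the shortfall, its equilibrium part of the pair it forms with starting material. Our reckoning, which skips the faster root, gives 75.4% for winter and 62.3% for summer, so winter.

The forecast says winter, 74.9% against 65.7%, the closed flask being “further along that path than the well-mixed tank”. On summer it stands above us, on winter below us.

The simulation gives winter: 74.9% in winter, 65.7% in summer. At 80.0 min the winter flask made isomer at 0.312 of the rate at which it used it up, each step taken net. The decade count, applied to target, gives 65.9% of the charge; the winter flask holds 64.6%.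

Read the winter flask at 20 min instead: 0.250 decades leave 56.3% of the distance, so the share comes to 42.8%. The computed share is 40.7%, with isomer at 37.9% and target at 26.0%: kinetic rather than thermodynamic control.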